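## Structural features

The target is a flavanone, (2S)-2-(3,4-dimethoxyphenyl)-5,7,8-trimethoxychroman-4-one. Ring A is a benzene ring (C4a, C5, C6, C7, C8, C8a) with methoxy groups at C5, C7 and C8 and one free position, C6. It is fused along C4a–C8a to ring C, a dihydropyranone made of O1, C2, C3 and the C4 ketone, and ring B, a benzene ring with methoxy groups at C3' and C4', is joined to C2 by the single bond C2–C1'. C2 is the only stereocentre and has no stereogenic neighbour, so the task is absolute and not relative stereocontrol. The fragile point is the O1–C2 bond: C2 is an aryl ether carbon beta to the ketone, so an enolate at C3 can expel the O1 phenoxide (retro-oxa-Michael opening to a 2'-hydroxychalcone), and reclosure would return racemic material. C2–H is also benzylic and next to oxygen, so forcing oxidants can carry ring C on to the flavone, and the 5-methoxy group peri to the carbonyl is the aryl ether most easily cleaved by Lewis acids. The real difficulty is therefore not the skeleton but two points of control: setting C2 and keeping it through every later step, and placing the ring A oxygens in the 5,7,8 and not the isomeric 5,6,7 arrangement. The key step uses the shape of ring B: C2', C3', C4' and C5' are the four carbons of symmetrical 2,3-dimethoxybuta-1,3-diene, and C1' with C6' are the two carbons of a terminal alkyne on C2, so ring B can be grown on a chromanone whose stereocentre already exists.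

## Logic of the disconnections

No skeletal bond is cut in the first move. Ring B of 13 is taken back by two hydrogen atoms, at C2' and C5', to 12. This is done because a 1,4-cyclohexadiene is the direct product of an alkyne–diene cycloaddition. The gain is a ring that can be made in one step from two pieces. The demand on the forward step is an oxidant that removes hydride from ring B faster than from C2–H and does not dehydrogenate C2–C3.

In 12 the bonds C1'–C2' and C5'–C6' are cut, giving 10 and 11. The cut is made there because 11 is symmetrical, so no regiochemical question arises and the two methoxy groups can only end at C3' and C4'. The gain is large: all of ring B with its oxygenation becomes a four-carbon reagent, and what remains is a chromanone with a two-carbon handle. The demand is a catalyst that joins an unpolarised alkyne and an electron-rich diene under neutral, base-free conditions, since a thermal reaction is not available and C2 must survive.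

The C(sp)–H bond of 10 is exchanged for a C–Si bond, giving 9. The reason is that the ethynyl group is best introduced from a monoprotected acetylene. The simplification is small, but it makes the next cut possible. The demand is an unmasking that never generates the C3 enolate.

In 9 the bond between C2 and the alkyne carbon is cut, giving 5 and 6. This is the point at which the stereocentre is removed, and 5 is flat and achiral. The gain is that the only stereocentre is set by a catalyst in a C–C bond formation. The demand is twofold: 5 is a vinylogous ester and must be activated (as 7), and the nucleophile must distinguish the two faces of the cation.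

In 5 the bonds O1–C2 and C2–C3 are cut, which removes C2 as a one-carbon unit at the formate oxidation level and leads through 4 to 3. The cut is made there because an ortho-hydroxy methyl ketone is the classical chromone precursor. The gain is a simple trisubstituted hydroxyacetophenone. The demand is a C-formylation equivalent of the methyl group followed by cyclisation with loss of the amine.

In 3 the bond C4–C4a is cut and the methyl group on the C8a oxygen is restored, leading through 2 to 1 and a two-carbon acyl unit. The cut is made there because 1 carries all four ring A oxygens and has two equivalent free positions, so the acylation has only one possible site. The gain is a symmetrical starting material. The demand is that ether cleavage in 2 selects the ortho methoxy group that has a second methoxy neighbour; cleavage of the other ortho group would lead into the 5,6,7 series.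

## Other disconnections considered

Alternative 1: The cut goes through C4a–C8a and C5–C6, so rings A and C open together and the bicycle becomes one chain, A1. In A1 a methoxyethynyl ketone (future C5, C4a, C4) is tethered through C3, C2 and O1 to a 1-oxy-2,3-bis(silyloxy)butadiene (future C8a, C8, C7, C6), with ring B and the C2 stereocentre already in place. In the forward direction, heating A1 would bring about a type 1 intramolecular Diels–Alder reaction, and DDQ in the same flask would aromatise the adduct to A2. Both silyl ethers would then have to be exchanged for methyl ethers.
- In its favour: two rings and two C–C bonds would form in one metal-free operation. The partners are electronically matched (electron-poor ynone, electron-rich diene) and tethered, which on mechanistic grounds is a more secure cycloaddition than the intermolecular, unpolarised one of the chosen plan; on this point the alternative is the better. The ring A pattern follows from connectivity alone, with no selective ether cleavage, which is also a point for the alternative.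
- Against it here: A1 combines a push–pull alkoxy ynone, a beta-alkoxy ketone whose benzylic C2–O bond can be lost by elimination (and the stereocentre with it), and a hydrolytically labile dienyl ether of defined Z geometry on a secondary benzylic oxygen. No short, safe way to such a chain is apparent, and the heat of the key step acts on all three weaknesses. Desilylation and double phenol methylation under base would follow, and base is what a flavanone tolerates least.
- Comparison: the chosen plan is ahead on step economy (robust intermediates, one step after the key step against three). On the closing DDQ aromatisation the two are equal.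

Alternative 2: The cut is C4a–C5 (with C8–C8a in the step before), so ring A is built last on a finished ring C. The precursor A3 is a 4-hydroxycyclobutenone, the adduct of a metallated cyclic enol ether and a squaric acid derivative. On heating in xylene it would undergo four-electron ring opening and six-electron closure onto C4a (Moore-type ring expansion) to give the hydroquinone A4. Double O-methylation, desilylation and oxidation at C4 would remain.
- In its favour: this is an established thermal route to highly oxygenated arenes, and the cyclobutenone assigns every ring A substituent its place, so ring A regiochemistry is at least as secure as in the chosen plan and arguably better. C4 is carried as a silyl ether, so no enolisable ketone flanks C2 until the last step. This is a clear advantage over the chosen plan, which has to guard C2 in every step after the alkynylation.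
- Against it here: metallation of the enol ether carbon needs a very strong base on a substrate with a benzylic C2–H and an allylic silyloxy leaving group. The addition must choose between the two different carbonyl groups of the dione. A4 is an electron-rich, air-sensitive hydroquinone whose two hydroxyls must both be methylated, and a stereocentre at C4 is made only to be destroyed.
- Comparison: three steps after the key step against one, and a longer way to A3 than to the alkyne of the chosen plan. The two key steps are on a par in that neither creates the stereocentre.

Alternative 3: The cut is the aryl ether bond O1–C8a. The precursor is the bromo diol A5, with all carbons, ring B and both carbinol centres in place. CuI with 3,4,7,8-tetramethyl-1,10-phenanthroline and Cs2CO3 would couple the C2 alkoxide with the aryl bromide (intramolecular Ullmann-type etherification) to give the chromanol A6, and one oxidation at C4 would finish the synthesis.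
- In its favour: only the C2 oxygen can reach C8a through a six-membered ring (the C4 oxygen would have to close a four-membered one), so site selectivity is built in. The ring A pattern is fixed by the bromoarene with no choice between ether groups, which is better than the chosen plan. C2 is set by acyclic carbonyl chemistry and no ketone flanks it until the end, so its configuration is safer than in the chosen plan. One step follows the key step, equal to the chosen plan.
- Against it here: the bromide sits between a methoxy group and the side chain on a very electron-rich ring, the slowest kind of substrate for copper insertion, so high temperature and carbonate base are needed. Under such conditions the C4 carbinol, benzylic to a ring with ortho and para oxygen donors, is prone to ionisation, dehydration or oxidation, and hydrodebromination competes. A5 needs a regio-defined pentasubstituted bromoarene and a second stereocentre that is sacrificed.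
- Comparison: the way to A5 is judged to cost about as many steps as the whole chosen route. The chosen key step makes two C–C bonds where this one makes a C–O bond, but the etherification is the more thoroughly tried reaction type, and on that count the alternative is the safer.

Key step: step 5

Remarks on the chemistry (assumptions, one line each):
- 1, 6 and 11 are taken to be catalogue chemicals and are used as bought.
- In step 3 the antipode of the P,N ligand StackPhos that leads to the (2S) adduct of 5 is meant; which antipode that is has to be assigned on the first run.
- The alkynyl, cyclohexadienyl and aryl groups on C2 all rank between O1 and C3, so the descriptor stays S from 8 to 13 without any change in spatial arrangement.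
- A ring A precursor of the trimethoxybenzoyl type would lack the oxygen that becomes O1 and would need a C–H oxidation; 1 carries all four ring A oxygens, and the C–H oxidation route is kept only as a fallback.

## Route

Step 1
Reactants: 1 1,2,3,5-tetramethoxybenzene
Product: 3 1-(2-hydroxy-3,4,6-trimethoxyphenyl)ethan-1-one, via tetramethoxyacetophenone 2 (not isolated)
Conditions: AcCl, AlCl3 (2.2 equiv), Et2O, 0 °C to rt; then ice, 2 M HCl
Reagents that add atoms: acetyl chloride, CC(Cl)=O
Why: Friedel–Crafts acylation can only strike the two equivalent free positions of 1 and gives 2 as its aluminium chelate; in that chelate the ortho methoxy group wedged between the acyl group and a second methoxy group is twisted out of the ring plane, is the more basic and the more strained, and is cleaved by chloride (chelation-controlled ortho-demethylation), so the free hydroxyl sits on the future C8a next to the future C8 methoxy group. Limiting AlCl3 and temperature should spare the other ortho methoxy group (future C5).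

Step 2
Reactants: 3 1-(2-hydroxy-3,4,6-trimethoxyphenyl)ethan-1-one
Product: 5 5,7,8-trimethoxy-4H-chromen-4-one, via enaminone 4 (not isolated)
Conditions: Me2NCH(OMe)2, 95 °C; then conc. HCl, CH2Cl2, 40 °C
Reagents that add atoms: N,N-dimethylformamide dimethyl acetal, COC(OC)N(C)C
Why: Condensation of the methyl ketone with the formamide acetal gives the enaminone 4; acid then adds the phenol to the beta carbon and expels dimethylamine (enaminone route to chromones), which supplies C2 and closes ring C.

Step 3
Reactants: 5 5,7,8-trimethoxy-4H-chromen-4-one; 6 ethynyl(trimethyl)silane (trimethylsilylacetylene)
Product: 9 (2S)-5,7,8-trimethoxy-2-[(trimethylsilyl)ethynyl]chroman-4-one, via silyloxybenzopyrylium triflate 7 (not isolated), via silyl enol ether 8 (not isolated)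
Conditions: TBSOTf (1.3 equiv), CuI (5 mol %), StackPhos (6 mol %, antipode giving 2S), iPr2NEt (1.5 equiv), toluene, −20 °C; then 2 M HCl, THF, rt
Reagents that add atoms: tert-butyldimethylsilyl trifluoromethanesulfonate, CC(C)(C)[Si](C)(C)OS(=O)(=O)C(F)(F)F (its silyl group stays in 7 and 8 only and is lost again on hydrolysis)
Why: O-Silylation turns the unreactive vinylogous ester into the benzopyrylium ion 7, and the acetylide formed from 6, CuI and the amine (monovalent copper) adds to C2 while bound to the chiral P,N ligand (copper-catalysed enantioselective alkynylation of chromones). The ligand shields one face of the planar cation and so sets C2 as S; acid hydrolysis of the silyl enol ether 8 releases the ketone.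

Step 4
Reactants: 9 (2S)-5,7,8-trimethoxy-2-[(trimethylsilyl)ethynyl]chroman-4-one
Product: 10 (2S)-2-ethynyl-5,7,8-trimethoxychroman-4-one
Conditions: TBAF (1.1 equiv), AcOH (1.5 equiv), THF, 0 °C
Reagents that add atoms: none
Why: Fluoride attacks the silicon of the alkynylsilane and acetic acid protonates the acetylide at once (buffered protodesilylation). The buffer keeps the C3 enolate from forming, so the retro-oxa-Michael pathway that would racemise C2 stays closed.

Step 5
Reactants: 10 (2S)-2-ethynyl-5,7,8-trimethoxychroman-4-one; 11 2,3-dimethoxybuta-1,3-diene
Product: 12 (2S)-2-(4,5-dimethoxycyclohexa-1,4-dien-1-yl)-5,7,8-trimethoxychroman-4-one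
Conditions: CoBr2(dppe) (10 mol %), Zn powder (20 mol %), ZnI2 (20 mol %), 11 (3 equiv), CH2Cl2, rt; filtration through basic Al2O3
Reagents that add atoms: none
Why: Zn powder reduces CoBr2(dppe) (divalent cobalt) to a monovalent cobalt species and ZnI2 frees a coordination site by halide abstraction; the metal binds 11 in its s-cis form and the alkyne of 10, couples them oxidatively to a cobaltacycle (a sigma-vinyl, η3-allyl species of trivalent cobalt) and forms the second C–C bond by reductive elimination, releasing 12 and the monovalent catalyst. The closest known reaction type is the cobalt-catalysed neutral Diels–Alder reaction of terminal alkynes with 2,3-disubstituted buta-1,3-dienes, which also accepts oxygen-substituted dienes; 10 and 11 are new partners for it. Ring B is closed by an intermolecular two-bond [4+2] annulation: C1' and C6' come from the alkyne, C2' to C5' from the diene, and the bonds C1'–C2' and C5'–C6' are both made on the metal. No stereocentre is created; C2 lies outside the reacting pi system and is not deprotonated in a base-free medium, so it should keep its configuration. The selectivity needed is chemoselectivity for cross cycloaddition over cyclotrimerisation of 10 and dimerisation of 11; the chelating diphosphine, which disfavours the bis(alkyne) cobaltacycle on the way to trimers, and the threefold excess of 11 should secure it. Regioselectivity does not arise because the two ends of 11 are equivalent, so the methoxy groups can only arrive at C3' and C4'. The ketone and aryl ethers of 10 are not pi partners for the catalyst, and the acid-labile bis(enol ether) 12 is protected by the non-aqueous work-up and is used at once.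

Step 6
Reactants: 12 (2S)-2-(4,5-dimethoxycyclohexa-1,4-dien-1-yl)-5,7,8-trimethoxychroman-4-one
Product: 13 (2S)-2-(3,4-dimethoxyphenyl)-5,7,8-trimethoxychroman-4-one
Conditions: DDQ (1.05 equiv), NaHCO3 (solid), toluene, 0 °C to rt
Reagents that add atoms: none
Why: DDQ abstracts hydride from a doubly allylic CH2 of the electron-rich bis(enol ether) ring and loss of a proton gives the arene (oxidative aromatisation of a 1,4-cyclohexadiene); this should be far faster than attack at C2–H or dehydrogenation of C2–C3, which need heat. Solid NaHCO3 keeps the acidic hydroquinone from hydrolysing the enol ethers before they are aromatised, and C2 is not involved.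

## Compound list

1 | 1,2,3,5-tetramethoxybenzene | COc1cc(OC)c(OC)c(OC)c1 | starting material
2 | 1-(2,3,4,6-tetramethoxyphenyl)ethan-1-one (present as its AlCl3 chelate) | CC(=O)c1c(OC)cc(OC)c(OC)c1OC | intermediate (not isolated)
3 | 1-(2-hydroxy-3,4,6-trimethoxyphenyl)ethan-1-one | CC(=O)c1c(OC)cc(OC)c(OC)c1O | intermediate
4 | (2E)-3-(dimethylamino)-1-(2-hydroxy-3,4,6-trimethoxyphenyl)prop-2-en-1-one | CN(C)/C=C/C(=O)c1c(OC)cc(OC)c(OC)c1O | intermediate (not isolated)
5 | 5,7,8-trimethoxy-4H-chromen-4-one | O=c1ccoc2c(OC)c(OC)cc(OC)c12 | intermediate
6 | ethynyl(trimethyl)silane | C#C[Si](C)(C)C | starting material
7 | 4-(tert-butyldimethylsilyloxy)-5,7,8-trimethoxychromenylium trifluoromethanesulfonate | COc1cc(OC)c2c(O[Si](C)(C)C(C)(C)C)cc[o+]c2c1OC.[O-]S(=O)(=O)C(F)(F)F | intermediate (not isolated)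
8 | (2S)-4-(tert-butyldimethylsilyloxy)-5,7,8-trimethoxy-2-[(trimethylsilyl)ethynyl]-2H-chromene | C[Si](C)(C)C#C[C@@H]1C=C(O[Si](C)(C)C(C)(C)C)c2c(OC)cc(OC)c(OC)c2O1 | intermediate (not isolated)
9 | (2S)-5,7,8-trimethoxy-2-[(trimethylsilyl)ethynyl]chroman-4-one | C[Si](C)(C)C#C[C@@H]1CC(=O)c2c(OC)cc(OC)c(OC)c2O1 | intermediate
10 | (2S)-2-ethynyl-5,7,8-trimethoxychroman-4-one | C#C[C@@H]1CC(=O)c2c(OC)cc(OC)c(OC)c2O1 | intermediate
11 | 2,3-dimethoxybuta-1,3-diene | C=C(OC)C(=C)OC | starting material
12 | (2S)-2-(4,5-dimethoxycyclohexa-1,4-dien-1-yl)-5,7,8-trimethoxychroman-4-one | COC1=C(OC)CC(=CC1)[C@@H]2CC(=O)c3c(OC)cc(OC)c(OC)c3O2 | intermediate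
13 | (2S)-2-(3,4-dimethoxyphenyl)-5,7,8-trimethoxychroman-4-one | COc1ccc([C@@H]2CC(=O)c3c(OC)cc(OC)c(OC)c3O2)cc1OC | target

## Step count and least certain steps

Total step count: 6 (steps 1 to 6).
Longest linear sequence: 6 steps, from 1 to 13; 6 and 11 enter as purchased reagents.

Step 5 (key step).
- What may go wrong: homo-oligomerisation of the terminal alkyne (cyclotrimerisation) may outrun the cross cycloaddition, or the electron-rich diene may be consumed by ZnI2-induced cationic oligomerisation before it reaches the metal. Both are possible because a bis(enol ether) diene and an alkyne carrying a chelating keto ether array (C4=O, 5-methoxy, O1) are untried partners for this catalyst, and the array can bind zinc or cobalt.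
- Fallback: it sets out from 5 and comes back at 13. Ring B is brought in ready-made instead of being grown, by rhodium-catalysed asymmetric 1,4-addition of (3,4-dimethoxyphenyl)boronic acid to 5 ([Rh(OH)(cod)]2 with a chiral diene or an electron-poor chiral bisphosphine, aqueous dioxane), a known way from chromones to 2-arylchromanones, with the ligand antipode chosen for 2S. New compounds on this way: none F0.

Step 3.
- What may go wrong: the addition may be sluggish or poorly face-selective. Three methoxy donors stabilise the cation 7 and lower its electrophilicity at C2, and the 5-methoxy group peri to the bulky silyloxy group distorts it, so a slow, unselective background addition could erode the enantiomeric purity.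
- Fallback: it sets out from 5 and comes back at 9. Asymmetric catalysis is replaced by resolution: the same benzopyrylium alkynylation without chiral ligand (TBSOTf, CuI, iPr2NEt, then acid) should give racemic 5,7,8-trimethoxy-2-[(trimethylsilyl)ethynyl]chroman-4-one F1. Preparative chromatography on a chiral stationary phase then separates 9 from (2R)-5,7,8-trimethoxy-2-[(trimethylsilyl)ethynyl]chroman-4-one F2, which is set aside.

Step 4.
- What may go wrong: partial racemisation by reversible ring opening. Fluoride is basic enough to form the C3 enolate if the buffer is overrun locally, and the enolate expels the O1 phenoxide.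
- Fallback: it sets out from 9 and comes back at 10. The acidifying carbonyl is removed before silicon is touched.
  - NaBH4, MeOH, 0 °C should reduce 9 to (2S)-5,7,8-trimethoxy-2-[(trimethylsilyl)ethynyl]chroman-4-ol F3 (C4 epimers, of no consequence).
  - K2CO3, MeOH removes the silyl group to give (2S)-2-ethynyl-5,7,8-trimethoxychroman-4-ol F4; base is harmless here because no enolisable ketone flanks C2.
  - Dess–Martin periodinane with NaHCO3 in CH2Cl2 restores the ketone and gives 10. Acid is avoided throughout because the C4 carbinol is a strongly activated benzylic alcohol.

Step 1.
- What may go wrong: ether cleavage at the wrong site or to the wrong extent (loss of the unflanked ortho methoxy group, or of both ortho groups), which would lead into the 5,6,7 series. The selection rests only on the different environments of two ortho ether groups in one chelate.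
- Fallback: it cannot set out from a numbered compound because the fault would lie in the first step. It sets out from purchased 2,4,5-trimethoxybenzoic acid F5 and comes back at 3. The oxygen that becomes O1 is introduced by directed C–H functionalisation instead of being unveiled by ether cleavage.
  - Carboxylate-directed ortho-lithiation (s-BuLi, TMEDA, THF, −78 °C) at the position between the carboxylate and the 5-methoxy group, quench with B(OMe)3 and oxidation with H2O2 in the same flask should give 2-hydroxy-3,4,6-trimethoxybenzoic acid F6. It is worked up cold and only weakly acidic, since such electron-rich salicylic acids decarboxylate easily.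
  - MeLi (excess, THF, 0 °C) converts F6 through its geminal dialkoxide into 3.

## Further compounds

F0 | step 5 | none | none
F1 | step 3 | racemic 5,7,8-trimethoxy-2-[(trimethylsilyl)ethynyl]chroman-4-one | C[Si](C)(C)C#CC1CC(=O)c2c(OC)cc(OC)c(OC)c2O1
F2 | step 3 | (2R)-5,7,8-trimethoxy-2-[(trimethylsilyl)ethynyl]chroman-4-one | C[Si](C)(C)C#C[C@H]1CC(=O)c2c(OC)cc(OC)c(OC)c2O1
F3 | step 4 | (2S)-5,7,8-trimethoxy-2-[(trimethylsilyl)ethynyl]chroman-4-ol (C4 epimers) | C[Si](C)(C)C#C[C@@H]1CC(O)c2c(OC)cc(OC)c(OC)c2O1
F4 | step 4 | (2S)-2-ethynyl-5,7,8-trimethoxychroman-4-ol (C4 epimers) | C#C[C@@H]1CC(O)c2c(OC)cc(OC)c(OC)c2O1
F5 | step 1 | 2,4,5-trimethoxybenzoic acid | COc1cc(OC)c(C(=O)O)cc1OC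
F6 | step 1 | 2-hydroxy-3,4,6-trimethoxybenzoic acid | COc1cc(OC)c(C(=O)O)c(O)c1OC
A1 | alternative 1 | (5S)-5-{[(1Z)-2,3-bis(tert-butyldimethylsilyloxy)buta-1,3-dien-1-yl]oxy}-5-(3,4-dimethoxyphenyl)-1-methoxypent-1-yn-3-one | COC#CC(=O)C[C@H](O/C=C(\O[Si](C)(C)C(C)(C)C)C(=C)O[Si](C)(C)C(C)(C)C)c1ccc(OC)c(OC)c1
A2 | alternative 1 | (2S)-7,8-bis(tert-butyldimethylsilyloxy)-2-(3,4-dimethoxyphenyl)-5-methoxychroman-4-one | COc1ccc([C@@H]2CC(=O)c3c(OC)cc(O[Si](C)(C)C(C)(C)C)c(O[Si](C)(C)C(C)(C)C)c3O2)cc1OC
A3 | alternative 2 | 4-[(2S,4S)-4-(tert-butyldimethylsilyloxy)-2-(3,4-dimethoxyphenyl)-3,4-dihydro-2H-pyran-6-yl]-4-hydroxy-3-methoxycyclobut-2-en-1-one (either configuration at the carbinol carbon) | COc1ccc([C@@H]2C[C@H](O[Si](C)(C)C(C)(C)C)C=C(C3(O)C(OC)=CC3=O)O2)cc1OC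
A4 | alternative 2 | (2S,4S)-4-(tert-butyldimethylsilyloxy)-2-(3,4-dimethoxyphenyl)-7-methoxychroman-5,8-diol | COc1ccc([C@@H]2C[C@H](O[Si](C)(C)C(C)(C)C)c3c(O)cc(OC)c(O)c3O2)cc1OC
A5 | alternative 3 | (1S,3S)-1-(2-bromo-3,4,6-trimethoxyphenyl)-3-(3,4-dimethoxyphenyl)propane-1,3-diol | COc1ccc([C@@H](O)C[C@H](O)c2c(OC)cc(OC)c(OC)c2Br)cc1OC
A6 | alternative 3 | (2S,4S)-2-(3,4-dimethoxyphenyl)-5,7,8-trimethoxychroman-4-ol | COc1ccc([C@@H]2C[C@H](O)c3c(OC)cc(OC)c(OC)c3O2)cc1OC
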